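**Plan**
1. Retrosynthesis: the C9=CHBr bond (Wittig) and the C9 carbonyl (allylic oxidation) are removed first. Ring B is then opened at C6–C7. The C3–Br bond, the C1–C6 epoxide oxygen and the C6–C11 bond follow, leading back to (4R,6R)-actinol and a five-carbon (Z)-vinylsilane chain.
2. Forward: ring A is bought as actinol and its enol triflate is joined to the chain at C6–C11 (Negishi). Hydroxyl-directed epoxidation and Appel bromination follow. Ring B closes last, by Lewis-acid opening of the tetrasubstituted epoxide with ipso attack of the vinylsilane.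
3. Enabling feature: in ring A the carbinol carbon C1(OH)(CH3) and the spiro carbon C6 are adjacent, with the oxygen anti to the vinylic carbon C7 of ring B, and the C7=C8 double bond starts at the spiro carbon. This is the imprint of an anti opening of a 2,6,6-trimethylcyclohexene oxide at its chain-bearing carbon by a vinylsilane hanging from that same carbon.
4. Stereochemistry: C3 comes from actinol and is inverted once by SN2 bromination. C1 is set by epoxidation syn to the C3 hydroxyl. C6 is set by inversion at the epoxide carbon in the key step. The E bromoalkene comes from a kinetically controlled Wittig reaction.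

Key step: step 9

Remark: (4R,6R)-actinol and (5-chloropent-1-yn-1-yl)trimethylsilane are taken as purchasable; atoms are numbered as in the spiro[5.5]undecane skeleton of the target (C1 carbinol, C3 CHBr, C5 CMe2, C6 spiro, C7=C8, C9 bearing =CHBr, C10, C11).

**Route**

Step 1
Reactants: 1 (4R,6R)-4-hydroxy-2,2,6-trimethylcyclohexan-1-one ((4R,6R)-actinol)
Product: 2 (4R,6R)-4-[(tert-butyldimethylsilyl)oxy]-2,2,6-trimethylcyclohexan-1-one
Conditions: TBSCl, imidazole, DMF, rt
Reagents that add atoms: tert-butyldimethylsilyl chloride, CC(C)(C)[Si](C)(C)Cl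
Why: Imidazole-promoted silylation of the secondary alcohol, needed because a free hydroxyl would be triflated in step 2; no stereocentre is touched.

Step 2
Reactants: 2 (4R,6R)-4-[(tert-butyldimethylsilyl)oxy]-2,2,6-trimethylcyclohexan-1-one
Product: 4 (4R)-4-[(tert-butyldimethylsilyl)oxy]-2,6,6-trimethylcyclohex-1-en-1-yl trifluoromethanesulfonate, via lithium enolate 3 (not isolated)
Conditions: LiN(i-Pr)2, THF, −78 → 0 °C; PhNTf2, −78 °C → rt; aq. NH4Cl
Reagents that add atoms: N-phenylbis(trifluoromethanesulfonimide), O=S(=O)(N(c1ccccc1)S(=O)(=O)C(F)(F)F)C(F)(F)F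
Why: The ketone can enolise only toward the methyl-bearing carbon (the other flank is quaternary), so O-triflation of the enolate should give a single tetrasubstituted enol triflate; the methyl-bearing stereocentre is erased on purpose and the silyloxy centre is untouched.

Step 3
Reactants: 5 (5-chloropent-1-yn-1-yl)trimethylsilane
Product: 6 [(1Z)-5-chloropent-1-en-1-yl]trimethylsilane
Conditions: H2 (1 atm), Pd/CaCO3 poisoned with Pb(OAc)2, quinoline, hexane, rt
Reagents that add atoms: none
Why: cis-Semihydrogenation of the silylalkyne on poisoned palladium (syn delivery of H2) sets the Z geometry that the ipso-cyclisation of step 9 needs; the alkyl chloride is inert.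

Step 4
Reactants: 6 [(1Z)-5-chloropent-1-en-1-yl]trimethylsilane
Product: 7 [(1Z)-5-iodopent-1-en-1-yl]trimethylsilane
Conditions: NaI, acetone, reflux
Reagents that add atoms: sodium iodide, [Na+].[I-]
Why: Finkelstein exchange (SN2 at a primary carbon, driven by precipitation of NaCl) provides the iodide required for zinc insertion.

Step 5
Reactants: 7 [(1Z)-5-iodopent-1-en-1-yl]trimethylsilane; 4 (4R)-4-[(tert-butyldimethylsilyl)oxy]-2,6,6-trimethylcyclohex-1-en-1-yl trifluoromethanesulfonate
Product: 9 tert-butyl(dimethyl){[(1R)-3,5,5-trimethyl-4-[(4Z)-5-(trimethylsilyl)pent-4-en-1-yl]cyclohex-3-en-1-yl]oxy}silane, via alkylzinc iodide 8 (not isolated)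
Conditions: Zn dust, LiCl, THF, 40 °C; then 4, Pd(OAc)2 (cat.), SPhos (cat.), THF, 50 °C
Reagents that add atoms: none
Why: Zinc insertion into the primary iodide followed by Negishi sp3–sp2 coupling with the hindered enol triflate (the bulky biarylphosphine favours oxidative addition and reductive elimination over β-hydride loss) forms the C6–C11 bond and the tetrasubstituted ring alkene; the silyl ether and the vinylsilane geometry are not affected.

Step 6
Reactants: 9 tert-butyl(dimethyl){[(1R)-3,5,5-trimethyl-4-[(4Z)-5-(trimethylsilyl)pent-4-en-1-yl]cyclohex-3-en-1-yl]oxy}silane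
Product: 10 (1R)-3,5,5-trimethyl-4-[(4Z)-5-(trimethylsilyl)pent-4-en-1-yl]cyclohex-3-en-1-ol
Conditions: Bu4NF, THF, 0 °C → rt; aq. NH4Cl
Reagents that add atoms: none
Why: Fluoride cleaves the silyl ether (strong Si–F bond) and frees the hydroxyl that directs step 7; the vinylic C–Si bond is not attacked under these conditions.

Step 7
Reactants: 10 (1R)-3,5,5-trimethyl-4-[(4Z)-5-(trimethylsilyl)pent-4-en-1-yl]cyclohex-3-en-1-ol
Product: 11 (1S,3S,6R)-1,5,5-trimethyl-6-[(4Z)-5-(trimethylsilyl)pent-4-en-1-yl]-7-oxabicyclo[4.1.0]heptan-3-ol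
Conditions: VO(acac)2 (cat.), t-BuOOH (decane solution), CH2Cl2, 0 °C → rt
Reagents that add atoms: tert-butyl hydroperoxide, CC(C)(C)OO
Why: Hydroxyl-directed epoxidation of a cyclic homoallylic alcohol: the vanadium-bound alkoxide delivers the peroxide oxygen to the ring alkene on the face that carries the hydroxyl (syn), which sets both epoxide carbons (the future C1 carbinol centre) and leaves the remote vinylsilane untouched.

Step 8
Reactants: 11 (1S,3S,6R)-1,5,5-trimethyl-6-[(4Z)-5-(trimethylsilyl)pent-4-en-1-yl]-7-oxabicyclo[4.1.0]heptan-3-ol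
Product: 12 (1R,4R,6S)-4-bromo-2,2,6-trimethyl-1-[(4Z)-5-(trimethylsilyl)pent-4-en-1-yl]-7-oxabicyclo[4.1.0]heptane
Conditions: PPh3, CBr4, 2,6-lutidine, CH2Cl2, 0 °C
Reagents that add atoms: carbon tetrabromide, BrC(Br)(Br)Br
Why: Appel bromination: bromide displaces the alkoxyphosphonium group by SN2 with inversion, which places bromine trans to the epoxide oxygen (the 3R centre of the target); the epoxide oxygen sits on the same face as the leaving group and cannot take part from the rear.

Step 9
Reactants: 12 (1R,4R,6S)-4-bromo-2,2,6-trimethyl-1-[(4Z)-5-(trimethylsilyl)pent-4-en-1-yl]-7-oxabicyclo[4.1.0]heptane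
Product: 13 (1S,3R,6S)-3-bromo-1,5,5-trimethylspiro[5.5]undec-7-en-1-ol
Conditions: MeAlCl2, CH2Cl2, −78 °C; aq. NaHCO3
Reagents that add atoms: none
Why: MeAlCl2 binds the oxirane oxygen and loosens the C–O bond at the chain-bearing carbon (future C6); the tethered (Z)-vinylsilane attacks this carbon through its silicon-bearing carbon (future C7) on the face opposite to the leaving oxygen, and the β-silyl cation at C8 then loses Me3Si to chloride, leaving the C7=C8 double bond exactly where silicon stood. The closest known reaction type is the Lewis-acid, epoxide-initiated cation–olefin cyclisation with a vinylsilane or allylsilane terminator, including spirocyclisations of 1-alkylcyclohexene oxides at the chain-bearing carbon. Ring B closes in the 6-exo mode with respect to the epoxide (the oxygen stays outside the new ring, on C1) and in the 6-endo mode with respect to the vinylsilane, the Z geometry being what lets ipso substitution with retention give a cis ring alkene. The new spiro centre C6 is set by inversion at the epoxide carbon, so the C6–C7 bond ends anti and the CH2CH2 arm (C11) syn to the C1 hydroxyl, whose own configuration was fixed in step 7 and is not touched; C3 is remote and unaffected. The step needs C–O cleavage at the chain-bearing and not the methyl-bearing epoxide carbon, attack through the silyl-bearing alkene carbon, and ring closure faster than 1,2-shift or proton loss from the tertiary cation: the tether reaches only the chain-bearing carbon through a six-membered transition state (the other carbon would need a 7-endo closure), this carbon is the more congested one (next to CMe2) so its C–O bond is the one that lengthens, and the β-silicon effect favours attack through C7 (six-membered ring) over attack through C8 (five-membered ring, α-silyl cation).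

Step 10
Reactants: 13 (1S,3R,6S)-3-bromo-1,5,5-trimethylspiro[5.5]undec-7-en-1-ol
Product: 14 (6S,7S,9R)-9-bromo-7-hydroxy-7,11,11-trimethylspiro[5.5]undec-1-en-3-one
Conditions: Rh2(cap)4 (cat., cap = caprolactamate), t-BuOOH, K2CO3, CH2Cl2, rt
Reagents that add atoms: tert-butyl hydroperoxide, CC(C)(C)OO
Why: Allylic C–H oxidation by tert-butylperoxyl radicals generated with the dirhodium caprolactamate catalyst: C9 is the only allylic methylene (C6 is quaternary), the mixed peroxide formed there collapses to the enone, and the other allyl terminus C7 is neopentylic and shielded; hydroxyl, bromide and stereocentres are unaffected.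

Step 11
Reactants: 14 (6S,7S,9R)-9-bromo-7-hydroxy-7,11,11-trimethylspiro[5.5]undec-1-en-3-one
Product: 15 (1S,3R,6S,9E)-3-bromo-9-(bromomethylidene)-1,5,5-trimethylspiro[5.5]undec-7-en-1-ol
Conditions: [Ph3PCH2Br]Br (slight excess over base), NaN(SiMe3)2, THF, −78 °C; then 14, −78 → 0 °C
Reagents that add atoms: (bromomethyl)triphenylphosphonium bromide, BrC[P+](c1ccccc1)(c1ccccc1)c1ccccc1.[Br-]
Why: Wittig bromomethylenation of the enone carbonyl under kinetic control, in which the bromine of the semi-stabilised ylide is expected to end on the side of the bulkier sp3 CH2 (C10) and away from the flat vinylic C8–H, i.e. the E alkene; base is kept below the amount of phosphonium salt so that the tertiary hydroxyl is not deprotonated, and any Z isomer would be removed by chromatography.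

**Compound list**

1 | (4R,6R)-4-hydroxy-2,2,6-trimethylcyclohexan-1-one | CC1(C)C[C@H](O)C[C@@H](C)C1=O | starting material
2 | (4R,6R)-4-[(tert-butyldimethylsilyl)oxy]-2,2,6-trimethylcyclohexan-1-one | CC1(C)C[C@H](O[Si](C)(C)C(C)(C)C)C[C@@H](C)C1=O | intermediate
3 | lithium (4R)-4-[(tert-butyldimethylsilyl)oxy]-2,6,6-trimethylcyclohex-1-en-1-olate | CC1(C)C[C@H](O[Si](C)(C)C(C)(C)C)CC(C)=C1[O-].[Li+] | intermediate (not isolated)
4 | (4R)-4-[(tert-butyldimethylsilyl)oxy]-2,6,6-trimethylcyclohex-1-en-1-yl trifluoromethanesulfonate | CC1(C)C[C@H](O[Si](C)(C)C(C)(C)C)CC(C)=C1OS(=O)(=O)C(F)(F)F | intermediate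
5 | (5-chloropent-1-yn-1-yl)trimethylsilane | C[Si](C)(C)C#CCCCCl | starting material
6 | [(1Z)-5-chloropent-1-en-1-yl]trimethylsilane | C[Si](C)(C)/C=C\CCCCl | intermediate
7 | [(1Z)-5-iodopent-1-en-1-yl]trimethylsilane | C[Si](C)(C)/C=C\CCCI | intermediate
8 | iodo[(4Z)-5-(trimethylsilyl)pent-4-en-1-yl]zinc | C[Si](C)(C)/C=C\CCC[Zn]I | intermediate (not isolated)
9 | tert-butyl(dimethyl){[(1R)-3,5,5-trimethyl-4-[(4Z)-5-(trimethylsilyl)pent-4-en-1-yl]cyclohex-3-en-1-yl]oxy}silane | CC1(C)C[C@H](O[Si](C)(C)C(C)(C)C)CC(C)=C1CCC/C=C\[Si](C)(C)C | intermediate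
10 | (1R)-3,5,5-trimethyl-4-[(4Z)-5-(trimethylsilyl)pent-4-en-1-yl]cyclohex-3-en-1-ol | CC1(C)C[C@H](O)CC(C)=C1CCC/C=C\[Si](C)(C)C | intermediate
11 | (1S,3S,6R)-1,5,5-trimethyl-6-[(4Z)-5-(trimethylsilyl)pent-4-en-1-yl]-7-oxabicyclo[4.1.0]heptan-3-ol | CC1(C)C[C@H](O)C[C@]2(C)O[C@]12CCC/C=C\[Si](C)(C)C | intermediate
12 | (1R,4R,6S)-4-bromo-2,2,6-trimethyl-1-[(4Z)-5-(trimethylsilyl)pent-4-en-1-yl]-7-oxabicyclo[4.1.0]heptane | CC1(C)C[C@@H](Br)C[C@]2(C)O[C@]12CCC/C=C\[Si](C)(C)C | intermediate
13 | (1S,3R,6S)-3-bromo-1,5,5-trimethylspiro[5.5]undec-7-en-1-ol | CC1(C)C[C@@H](Br)C[C@](C)(O)[C@@]12C=CCCC2 | intermediate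
14 | (6S,7S,9R)-9-bromo-7-hydroxy-7,11,11-trimethylspiro[5.5]undec-1-en-3-one | CC1(C)C[C@@H](Br)C[C@](C)(O)[C@@]12C=CC(=O)CC2 | intermediate
15 | (1S,3R,6S,9E)-3-bromo-9-(bromomethylidene)-1,5,5-trimethylspiro[5.5]undec-7-en-1-ol | CC1(C)C[C@@H](Br)C[C@](C)(O)[C@@]12C=C/C(=C/Br)CC2 | target

**Step count and risks**

Total steps: 11. Longest linear sequence: 9 (steps 1, 2, 5–11; the branch through steps 3, 4, 5–11 is equally long).

Steps most likely to fail:

1. Step 9. Ionisation at the methyl-bearing epoxide carbon, or 1,2-alkyl shift (ring contraction) and proton loss from the tertiary cation, may outrun capture by the only moderately nucleophilic vinylsilane. Fallback, from 12 back to 13: the π-nucleophile is replaced by a carbanion. Iododesilylation of 12 (N-iodosuccinimide, MeCN, 0 °C, retention of geometry) should give (1R,4R,6S)-4-bromo-1-[(4Z)-5-iodopent-4-en-1-yl]-2,2,6-trimethyl-7-oxabicyclo[4.1.0]heptane F1. Iodine–magnesium exchange (i-PrMgCl·LiCl, THF, −20 °C) then gives chloro{(1Z)-5-[(1R,4R,6S)-4-bromo-2,2,6-trimethyl-7-oxabicyclo[4.1.0]heptan-1-yl]pent-1-en-1-yl}magnesium F2, which is not isolated. On activation of the epoxide with BF3·OEt2 at −78 °C, a Parham-type 6-exo alkylation at the chain-bearing epoxide carbon, again with inversion, should close ring B and give 13.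

2. Step 11. Control of the geometry of the new exocyclic double bond may be insufficient, and retro-vinylogous-aldol fragmentation may occur if the tertiary hydroxyl is deprotonated. Fallback, from 14 to 15: the bromomethylidene is built in two stages under neutral conditions. Dibromo-olefination of 14 (CBr4, P(Oi-Pr)3, CH2Cl2, 0 °C → rt) gives (1S,3R,6S)-3-bromo-9-(dibromomethylidene)-1,5,5-trimethylspiro[5.5]undec-7-en-1-ol F3. Palladium-catalysed hydrogenolysis (Pd(PPh3)4, Bu3SnH, toluene, rt) should then remove the bromine syn to the flat vinylic C8–H, because this is the less shielded C–Br bond and lies next to the diene to which zerovalent palladium binds. The bromine syn to C10 remains, which is 15.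

3. Step 8. E2 elimination and acid-induced opening of the epoxide may compete with SN2 at a ring carbon whose rear side is partly screened by an axial methyl group.

**Further compounds**

F1 | step 9 | (1R,4R,6S)-4-bromo-1-[(4Z)-5-iodopent-4-en-1-yl]-2,2,6-trimethyl-7-oxabicyclo[4.1.0]heptane | CC1(C)C[C@@H](Br)C[C@]2(C)O[C@]12CCC/C=C\I
F2 | step 9 | chloro{(1Z)-5-[(1R,4R,6S)-4-bromo-2,2,6-trimethyl-7-oxabicyclo[4.1.0]heptan-1-yl]pent-1-en-1-yl}magnesium | CC1(C)C[C@@H](Br)C[C@]2(C)O[C@]12CCC/C=C\[Mg]Cl
F3 | step 11 | (1S,3R,6S)-3-bromo-9-(dibromomethylidene)-1,5,5-trimethylspiro[5.5]undec-7-en-1-ol | CC1(C)C[C@@H](Br)C[C@](C)(O)[C@@]12C=CC(=C(Br)Br)CC2
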